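**Plan**

- Retrosynthesis: the three MOM ethers are removed last and the C4 ketone is traced back to a C4 methyl ether. Ring C is then cut at O1–C2 and C3–C4 in one operation; further cuts are C6–C1″ (geranyl to ring A), C4–C4a (formyl group) and the enol C–O bond of the two-carbon piece.
- Enabling feature: O1, C8a, C4a and C4 form a 1-oxadiene held inside the ring A phenol (an ortho-quinone methide once C4 is an oxocarbenium carbon). Ring C therefore lacks only the C2=C3 unit, which arrives with ring B and the C3 oxygen already attached.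
- Forward, ring A: phloroglucinol is geranylated between two MOM ethers by directed lithiation, then ortho-formylated at a mirror-symmetric phenol, so the chain can only end up at C6.
- Forward, ring B: an E enol acetate is made from 4-hydroxybenzaldehyde through an alkenylboron compound of fixed geometry.
- Ring C forms last, in the [4+2] step; acetate methanolysis, C4 ether hydrolysis, benzylic oxidation and MOM removal finish the synthesis.
- Stereochemistry: 2,3-trans comes from the E alkene, the absolute configuration (2R,3R) from the chiral phosphate counter-ion in the cycloaddition; the C4 centre made there is erased on oxidation.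

Key step: step 10

In step 10 the phosphoric acid is taken as whichever enantiomer exposes the alkene face that leads to the (2R) series.

Naming note: flavan numbering is used; geranyl = (2E)-3,7-dimethylocta-2,6-dien-1-yl; MOM = methoxymethyl; TIPS = triisopropylsilyl; TRIP = 3,3′-bis(2,4,6-triisopropylphenyl)-1,1′-binaphthyl-2,2′-diyl hydrogen phosphate.

**Route**

Step 1
Reactants: 1 phloroglucinol
Product: 2 3,5-bis(methoxymethoxy)phenol
Conditions: MOMCl (2.0 equiv), i-Pr2NEt (2.5 equiv), DMF, 0 °C to rt; chromatography
Reagents that add atoms: chloromethyl methyl ether, COCCl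
Why: Williamson-type O-alkylation of a threefold-symmetric triphenol with two equivalents of MOMCl should give the bis-ether as the main component of a statistical mixture, from which it is separated while the mono-ether is resubmitted.

Step 2
Reactants: 2 3,5-bis(methoxymethoxy)phenol
Product: 3 [3,5-bis(methoxymethoxy)phenoxy]triisopropylsilane
Conditions: TIPSCl, imidazole, DMF, rt
Reagents that add atoms: chlorotriisopropylsilane, CC(C)[Si](Cl)(C(C)C)C(C)C
Why: imidazole-promoted silylation of the remaining phenol should install a base-stable, poorly coordinating group that marks the future O1 and prevents phenoxide formation during lithiation.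

Step 3
Reactants: 3 [3,5-bis(methoxymethoxy)phenoxy]triisopropylsilane; 4 geranyl bromide
Product: 6 [4-geranyl-3,5-bis(methoxymethoxy)phenoxy]triisopropylsilane, via aryllithium 5 (not isolated)
Conditions: n-BuLi, THF, 0 °C; then CuBr·SMe2 (10 mol%), 4, −78 °C to rt
Reagents that add atoms: none
Why: directed ortho-metalation should occur at the carbon flanked by both MOM ethers (cooperative chelation, the TIPS ether does not direct), and copper-catalysed SN2 allylation of the aryl metal with the primary allylic bromide should attach the chain with its E alkene unchanged.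

Step 4
Reactants: 6 [4-geranyl-3,5-bis(methoxymethoxy)phenoxy]triisopropylsilane
Product: 7 4-geranyl-3,5-bis(methoxymethoxy)phenol
Conditions: TBAF, THF, 0 °C; aq NH4Cl
Reagents that add atoms: none
Why: fluoride cleavage of an aryl silyl ether should leave MOM ethers and alkenes untouched and give a mirror-symmetric phenol whose two ortho positions are equivalent.

Step 5
Reactants: 7 4-geranyl-3,5-bis(methoxymethoxy)phenol
Product: 9 5-geranyl-2-hydroxy-4,6-bis(methoxymethoxy)benzaldehyde, via benzylic alcohol 8 (not isolated)
Conditions: MgCl2, Et3N, (CH2O)n, THF, reflux; aq NH4Cl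
Reagents that add atoms: paraformaldehyde (as formaldehyde), C=O
Why: Casnati–Skattebøl ortho-formylation (the magnesium phenoxide delivers formaldehyde to the ortho carbon and the benzylic alkoxide is oxidised by a second formaldehyde in an Oppenauer-type hydride transfer) should give a single aldehyde because both ortho positions are the same, which places geranyl at the future C6.

Step 6
Reactants: 10 4-hydroxybenzaldehyde
Product: 11 4-(methoxymethoxy)benzaldehyde
Conditions: MOMCl, i-Pr2NEt, CH2Cl2, 0 °C to rt
Reagents that add atoms: chloromethyl methyl ether, COCCl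
Why: base-mediated O-alkylation of a phenol, to which the aldehyde is inert.

Step 7
Reactants: 11 4-(methoxymethoxy)benzaldehyde; 12 bis[(pinacolato)boryl]methane
Product: 14 (E)-2-{2-[4-(methoxymethoxy)phenyl]ethenyl}-4,4,5,5-tetramethyl-1,3,2-dioxaborolane, via lithiated diborylmethane 13 (not isolated)
Conditions: LiTMP (lithium 2,2,6,6-tetramethylpiperidide), THF, 0 °C; then 11, −78 °C to rt; aq NH4Cl
Reagents that add atoms: none
Why: boron-Wittig olefination, in which the α-boryl carbanion adds to the aldehyde and syn B–O elimination should give the trans-alkenylboronate selectively.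

Step 8
Reactants: 14 (E)-2-{2-[4-(methoxymethoxy)phenyl]ethenyl}-4,4,5,5-tetramethyl-1,3,2-dioxaborolane
Product: 15 potassium (E)-trifluoro{2-[4-(methoxymethoxy)phenyl]ethenyl}borate
Conditions: KHF2 (aq), MeOH, rt
Reagents that add atoms: potassium hydrogen difluoride, [K+].[F-].F
Why: standard fluoride exchange of a pinacol boronate should give the crystalline trifluoroborate with the alkene geometry unchanged.

Step 9
Reactants: 15 potassium (E)-trifluoro{2-[4-(methoxymethoxy)phenyl]ethenyl}borate
Product: 16 (E)-2-[4-(methoxymethoxy)phenyl]ethenyl acetate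
Conditions: AcOH, CuBr (10 mol%), DMAP (20 mol%), 4 Å MS, O2 (1 atm), MeCN, 40 °C
Reagents that add atoms: acetic acid, CC(=O)O
Why: copper-catalysed aerobic oxidative C–O coupling of an alkenyltrifluoroborate with a carboxylic acid (Chan–Lam–Evans type) proceeds with retention at the alkene and should give only the E enol ester.

Step 10
Reactants: 9 5-geranyl-2-hydroxy-4,6-bis(methoxymethoxy)benzaldehyde; 16 (E)-2-[4-(methoxymethoxy)phenyl]ethenyl acetate
Product: 19 (2R,3S,4RS)-3-acetoxy-6-geranyl-4-methoxy-5,7,4′-tris(methoxymethoxy)flavan (2,3-trans; C4 epimers), via dimethyl acetal 17 (not isolated), via methoxy ortho-quinone methide 18 (not isolated)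
Conditions: HC(OMe)3 (1.5 equiv), TRIP (10 mol%, its enantiomer chosen for (2R,3S)-19), 16 (1.5 equiv), toluene, −20 °C to rt
Reagents that add atoms: trimethyl orthoformate, COC(OC)OC
Why: Proposed new method: acid-catalysed acetalisation of 9 and ionisation of acetal 17 should give the 4-methoxy ortho-quinone methide 18, present as its O-protonated oxocarbenium form hydrogen-bonded and ion-paired to the chiral phosphate; the enol acetate attacks the cationic carbon through its acetoxy-bearing carbon (C3–C4) and the resulting 4-alkoxybenzyl cation is captured by the phenol oxygen (O1–C2), an asynchronous inverse-electron-demand oxa-[4+2] process. The closest known reactions are Brønsted-acid-catalysed three-component chroman syntheses from salicylaldehydes, orthoformates and styrenes or enol ethers, and chiral-phosphoric-acid-catalysed ortho-quinone methide cycloadditions; a β-acyloxystyrene partner and enantiocontrol with an alkoxy-substituted methide have not been shown. Ring C closes as a six-membered ring in this single [4+2] event, with O1–C2 formed last by collapse of the phenol onto the benzylic cation. C2 and C3 become trans because the E geometry is carried through a concerted or rapidly collapsing pathway (trans-diequatorial is also the thermodynamic outcome), their absolute sense is fixed by the alkene face left open in the phosphate-bound ion pair, and C4 forms as an epimer mixture that is removed later. The step needs flavan rather than isoflavan regiochemistry, which the 4-alkoxyphenyl group secures as a far better cation-stabilising group than acetoxy, and it needs chemoselectivity over the geranyl alkenes, which is secured by the higher nucleophilicity of the donor-substituted styrene and by the meta placement of the chain, from which no ring can close onto C4.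

Step 11
Reactants: 19 (2R,3S,4RS)-3-acetoxy-6-geranyl-4-methoxy-5,7,4′-tris(methoxymethoxy)flavan
Product: 20 (2R,3S,4RS)-6-geranyl-4-methoxy-5,7,4′-tris(methoxymethoxy)flavan-3-ol
Conditions: K2CO3 (0.3 equiv), MeOH, rt
Reagents that add atoms: none
Why: carbonate-catalysed transesterification (Zemplén-type methanolysis) should remove the acetate; at this oxidation level neither C2 nor C3 can epimerise, and MOM and methyl ethers are stable to base.

Step 12
Reactants: 20 (2R,3S,4RS)-6-geranyl-4-methoxy-5,7,4′-tris(methoxymethoxy)flavan-3-ol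
Product: 21 (2R,3S,4RS)-6-geranyl-5,7,4′-tris(methoxymethoxy)flavan-3,4-diol
Conditions: PPTS (20 mol%), acetone/H2O (4:1), 0.01 M, rt
Reagents that add atoms: water, O
Why: SN1 solvolysis, in which the C4 methyl ether ionises under very mild acid because the cation is stabilised by O1 and the C5 and C7 oxygens; water in large excess at high dilution should capture it before another arene can, and phenolic MOM ethers need much stronger acid.

Step 13
Reactants: 21 (2R,3S,4RS)-6-geranyl-5,7,4′-tris(methoxymethoxy)flavan-3,4-diol
Product: 22 (2R,3R)-6-geranyl-3-hydroxy-5,7,4′-tris(methoxymethoxy)flavan-4-one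
Conditions: activated MnO2 (15 equiv), CH2Cl2, rt
Reagents that add atoms: none
Why: MnO2 oxidises the benzylic C4 alcohol selectively over the aliphatic C3 alcohol, both C4 epimers converge on one ketone, and the neutral conditions should leave the 2,3-trans centres untouched (the C3 descriptor changes from S to R only through the CIP priority of C4).

Step 14
Reactants: 22 (2R,3R)-6-geranyl-3-hydroxy-5,7,4′-tris(methoxymethoxy)flavan-4-one
Product: 23 bonnaniol, (2R,3R)-6-geranyl-3,5,7,4′-tetrahydroxyflavan-4-one
Conditions: HCl (3 M aq), MeOH, 45 °C, short reaction time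
Reagents that add atoms: none
Why: acid-catalysed acetal exchange with methanol should remove the three aryl MOM ethers; the dihydroflavonol is stable to dilute acid with trans as the thermodynamic arrangement, and a short reaction time at moderate temperature limits addition of the phenols to the geranyl alkenes.

**Compound list**

1 | phloroglucinol | Oc1cc(O)cc(O)c1 | starting material
2 | 3,5-bis(methoxymethoxy)phenol | COCOc1cc(O)cc(OCOC)c1 | intermediate
3 | [3,5-bis(methoxymethoxy)phenoxy]triisopropylsilane | COCOc1cc(OCOC)cc(O[Si](C(C)C)(C(C)C)C(C)C)c1 | intermediate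
4 | geranyl bromide, (2E)-1-bromo-3,7-dimethylocta-2,6-diene | CC(C)=CCC/C(C)=C/CBr | starting material
5 | [2,6-bis(methoxymethoxy)-4-(triisopropylsilyloxy)phenyl]lithium | [Li]c1c(OCOC)cc(O[Si](C(C)C)(C(C)C)C(C)C)cc1OCOC | intermediate (not isolated)
6 | [4-geranyl-3,5-bis(methoxymethoxy)phenoxy]triisopropylsilane | CC(C)=CCC/C(C)=C/Cc1c(OCOC)cc(O[Si](C(C)C)(C(C)C)C(C)C)cc1OCOC | intermediate
7 | 4-geranyl-3,5-bis(methoxymethoxy)phenol | CC(C)=CCC/C(C)=C/Cc1c(OCOC)cc(O)cc1OCOC | intermediate
8 | 4-geranyl-2-(hydroxymethyl)-3,5-bis(methoxymethoxy)phenol | CC(C)=CCC/C(C)=C/Cc1c(OCOC)cc(O)c(CO)c1OCOC | intermediate (not isolated)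
9 | 5-geranyl-2-hydroxy-4,6-bis(methoxymethoxy)benzaldehyde | CC(C)=CCC/C(C)=C/Cc1c(OCOC)cc(O)c(C=O)c1OCOC | intermediate
10 | 4-hydroxybenzaldehyde | O=Cc1ccc(O)cc1 | starting material
11 | 4-(methoxymethoxy)benzaldehyde | COCOc1ccc(C=O)cc1 | intermediate
12 | bis[(pinacolato)boryl]methane, 2,2′-methylenebis(4,4,5,5-tetramethyl-1,3,2-dioxaborolane) | CC1(C)OB(CB2OC(C)(C)C(C)(C)O2)OC1(C)C | starting material
13 | [bis(4,4,5,5-tetramethyl-1,3,2-dioxaborolan-2-yl)methyl]lithium | [Li]C(B1OC(C)(C)C(C)(C)O1)B1OC(C)(C)C(C)(C)O1 | intermediate (not isolated)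
14 | (E)-2-{2-[4-(methoxymethoxy)phenyl]ethenyl}-4,4,5,5-tetramethyl-1,3,2-dioxaborolane | COCOc1ccc(/C=C/B2OC(C)(C)C(C)(C)O2)cc1 | intermediate
15 | potassium (E)-trifluoro{2-[4-(methoxymethoxy)phenyl]ethenyl}borate | COCOc1ccc(/C=C/[B-](F)(F)F)cc1.[K+] | intermediate
16 | (E)-2-[4-(methoxymethoxy)phenyl]ethenyl acetate | CC(=O)O/C=C/c1ccc(OCOC)cc1 | intermediate
17 | 2-(dimethoxymethyl)-4-geranyl-3,5-bis(methoxymethoxy)phenol | CC(C)=CCC/C(C)=C/Cc1c(OCOC)cc(O)c(C(OC)OC)c1OCOC | intermediate (not isolated)
18 | 4-geranyl-6-(methoxymethylidene)-3,5-bis(methoxymethoxy)cyclohexa-2,4-dien-1-one | CC(C)=CCC/C(C)=C/CC1=C(OCOC)C(=COC)C(=O)C=C1OCOC | intermediate (not isolated)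
19 | (2R,3S,4RS)-3-acetoxy-6-geranyl-4-methoxy-5,7,4′-tris(methoxymethoxy)flavan, 2,3-trans, C4 epimers | CC(C)=CCC/C(C)=C/Cc1c(OCOC)cc2c(c1OCOC)C(OC)[C@H](OC(C)=O)[C@@H](c1ccc(OCOC)cc1)O2 | intermediate
20 | (2R,3S,4RS)-6-geranyl-4-methoxy-5,7,4′-tris(methoxymethoxy)flavan-3-ol | CC(C)=CCC/C(C)=C/Cc1c(OCOC)cc2c(c1OCOC)C(OC)[C@H](O)[C@@H](c1ccc(OCOC)cc1)O2 | intermediate
21 | (2R,3S,4RS)-6-geranyl-5,7,4′-tris(methoxymethoxy)flavan-3,4-diol | CC(C)=CCC/C(C)=C/Cc1c(OCOC)cc2c(c1OCOC)C(O)[C@H](O)[C@@H](c1ccc(OCOC)cc1)O2 | intermediate
22 | (2R,3R)-6-geranyl-3-hydroxy-5,7,4′-tris(methoxymethoxy)flavan-4-one | CC(C)=CCC/C(C)=C/Cc1c(OCOC)cc2c(c1OCOC)C(=O)[C@H](O)[C@@H](c1ccc(OCOC)cc1)O2 | intermediate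
23 | bonnaniol, (2R,3R)-6-geranyl-3,5,7,4′-tetrahydroxyflavan-4-one | CC(C)=CCC/C(C)=C/Cc1c(O)cc2c(c1O)C(=O)[C@H](O)[C@@H](c1ccc(O)cc1)O2 | target

**Step count**

Total steps: 14. Longest linear sequence: 10 steps (phloroglucinol 1 to 23 through steps 1–5 and 10–14); the enol acetate branch (steps 6–9) joins at step 10.

**Steps most likely to fail**

Step 10. Three things may go wrong:
- C–C bond formation may be sluggish, since the acetoxy group lowers the nucleophilicity of the attacking alkene carbon while the trioxygenated oxocarbenium ion is strongly stabilised.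
- Facial selectivity may erode in a loosely bound ion pair.
- The product may re-ionise at C4 and then eliminate or arylate.

The fallback keeps the same two ring bonds but uses a dienophile class already established for this cycloaddition. It sets out from 11 and 9. Wittig methylenation of 11 (Ph3PCH3Br, KOt-Bu, THF) should give 1-ethenyl-4-(methoxymethoxy)benzene F1. The known acid-catalysed three-component chroman synthesis from a salicylaldehyde, HC(OMe)3 and a styrene, run on 9 and F1 with TRIP (again whichever enantiomer leads to the drawn C2 configuration), should give (2S,4RS)-6-geranyl-4-methoxy-5,7,4′-tris(methoxymethoxy)flavan F2. Mild aqueous acid (PPTS, acetone/H2O) should convert this into (2S,4RS)-6-geranyl-5,7,4′-tris(methoxymethoxy)flavan-4-ol F3, and MnO2 should oxidise it to (2S)-6-geranyl-5,7,4′-tris(methoxymethoxy)flavan-4-one F4. Enolate hydroxylation of F4 (LiN(SiMe3)2, THF, −78 °C, then 3-phenyl-2-(phenylsulfonyl)oxaziridine) should place the C3 hydroxyl anti to the C2 aryl group. The route is rejoined at 22.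

Step 13. The α-ketol formed may be oxidised further to the 3,4-dione and on to the flavonol, or the 3,4-diol may undergo glycol cleavage, if the oxidant does not stop at the benzylic alcohol. The fallback masks the C3 oxygen before C4 is adjusted and sets out from 20. Silylation (TBSCl, imidazole, DMF) should give (2R,3S,4RS)-3-(tert-butyldimethylsilyloxy)-6-geranyl-4-methoxy-5,7,4′-tris(methoxymethoxy)flavan F5. Solvolysis of the C4 ether (PPTS, acetone/H2O) should give (2R,3S,4RS)-3-(tert-butyldimethylsilyloxy)-6-geranyl-5,7,4′-tris(methoxymethoxy)flavan-4-ol F6. Dess–Martin periodinane (NaHCO3, CH2Cl2) should give (2R,3R)-3-(tert-butyldimethylsilyloxy)-6-geranyl-5,7,4′-tris(methoxymethoxy)flavan-4-one F7, in which only one alcohol was available for oxidation. HCl in MeOH should then remove the silyl ether and the three MOM ethers together, and the route is rejoined at 23.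

Step 14. Acid may trigger addition of the C5 or C7 phenol to the neighbouring geranyl alkene (chroman formation) or hydration of the chain, in competition with slow cleavage of the two hindered MOM ethers that flank it. The fallback avoids protic acid by passing through silyl ethers and sets out from 22. TMSOTf and 2,2′-bipyridyl (CH2Cl2, 0 °C) convert aryl MOM ethers into aryl trimethylsilyl ethers under buffered conditions and should also silylate the C3 hydroxyl, giving (2R,3R)-6-geranyl-3,5,7,4′-tetrakis(trimethylsilyloxy)flavan-4-one F8. Neutral hydrolysis (H2O/MeOH, rt) should then free the four hydroxyls, and the route is rejoined at 23.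

**Further compounds**

F1 | step 10 | 1-ethenyl-4-(methoxymethoxy)benzene | C=Cc1ccc(OCOC)cc1
F2 | step 10 | (2S,4RS)-6-geranyl-4-methoxy-5,7,4′-tris(methoxymethoxy)flavan | CC(C)=CCC/C(C)=C/Cc1c(OCOC)cc2c(c1OCOC)C(OC)C[C@@H](c1ccc(OCOC)cc1)O2
F3 | step 10 | (2S,4RS)-6-geranyl-5,7,4′-tris(methoxymethoxy)flavan-4-ol | CC(C)=CCC/C(C)=C/Cc1c(OCOC)cc2c(c1OCOC)C(O)C[C@@H](c1ccc(OCOC)cc1)O2
F4 | step 10 | (2S)-6-geranyl-5,7,4′-tris(methoxymethoxy)flavan-4-one | CC(C)=CCC/C(C)=C/Cc1c(OCOC)cc2c(c1OCOC)C(=O)C[C@@H](c1ccc(OCOC)cc1)O2
F5 | step 13 | (2R,3S,4RS)-3-(tert-butyldimethylsilyloxy)-6-geranyl-4-methoxy-5,7,4′-tris(methoxymethoxy)flavan | CC(C)=CCC/C(C)=C/Cc1c(OCOC)cc2c(c1OCOC)C(OC)[C@H](O[Si](C)(C)C(C)(C)C)[C@@H](c1ccc(OCOC)cc1)O2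
F6 | step 13 | (2R,3S,4RS)-3-(tert-butyldimethylsilyloxy)-6-geranyl-5,7,4′-tris(methoxymethoxy)flavan-4-ol | CC(C)=CCC/C(C)=C/Cc1c(OCOC)cc2c(c1OCOC)C(O)[C@H](O[Si](C)(C)C(C)(C)C)[C@@H](c1ccc(OCOC)cc1)O2
F7 | step 13 | (2R,3R)-3-(tert-butyldimethylsilyloxy)-6-geranyl-5,7,4′-tris(methoxymethoxy)flavan-4-one | CC(C)=CCC/C(C)=C/Cc1c(OCOC)cc2c(c1OCOC)C(=O)[C@H](O[Si](C)(C)C(C)(C)C)[C@@H](c1ccc(OCOC)cc1)O2
F8 | step 14 | (2R,3R)-6-geranyl-3,5,7,4′-tetrakis(trimethylsilyloxy)flavan-4-one | CC(C)=CCC/C(C)=C/Cc1c(O[Si](C)(C)C)cc2c(c1O[Si](C)(C)C)C(=O)[C@H](O[Si](C)(C)C)[C@@H](c1ccc(O[Si](C)(C)C)cc1)O2
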